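**Assumptions.** The target has no stereocentre and no stereogenic double bond, so there is nothing to set as a single enantiomer; the two racemic sp3 centres on the route sit in non-isolated intermediates (4, 9) and are destroyed. Compound 1 is taken as a catalogue compound (otherwise one step from 1,2,3,5-tetramethoxybenzene with AcCl/AlCl3).

**Retrosynthetic overview**
1. Target 10 ⇐ reductive C-prenylation of the isoflavone-5,8-quinone 8: one step installs the C6 prenyl group and both free hydroxyls (5-OH, 8-OH), with no protecting groups.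
2. Quinone 8 ⇐ oxidative demethylation of the 5-hydroxy-8-methoxy isoflavone 6 ⇐ peri-selective demethylation of hexamethoxy isoflavone 5.
3. Isoflavone 5 ⇐ oxidative 1,2-aryl migration of chalcone 3, in place of the usual deoxybenzoin/C1 or 3-iodochromone/Suzuki disconnection.
4. Chalcone 3 ⇐ acetophenone 1 + aldehyde 2.
5. Ring order: A and B rings are bought as arenes; the pyranone C ring forms in step 2; the A ring is taken arene → quinone (step 4) → hydroquinone (step 5).

**Route**

Step 1
Reactants: 1 1-(2-hydroxy-3,4,6-trimethoxyphenyl)ethan-1-one; 2 2,4,5-trimethoxybenzaldehyde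
Product: 3 (E)-1-(2-hydroxy-3,4,6-trimethoxyphenyl)-3-(2,4,5-trimethoxyphenyl)prop-2-en-1-one
Conditions: KOH (50% aq, 10 equiv), EtOH, rt, 48 h; then cold 1 M HCl
Reagents that add atoms: none
Why: Claisen–Schmidt aldol condensation of the methyl ketone enolate with a non-enolisable aldehyde, where E1cB dehydration gives the conjugated E-enone and the phenolate form prevents flavanone closure.

Step 2
Reactants: 3 (E)-1-(2-hydroxy-3,4,6-trimethoxyphenyl)-3-(2,4,5-trimethoxyphenyl)prop-2-en-1-one
Product: 5 5,7,8-trimethoxy-3-(2,4,5-trimethoxyphenyl)-4H-chromen-4-one, via dimethyl acetal 4 (not isolated)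
Conditions: Tl(NO3)3·3H2O (1.1 equiv), MeOH/HC(OMe)3 1:1, rt, 16 h; filter; then 10% aq HCl, 50 °C, 3 h
Reagents that add atoms: methanol, CO (its two MeO groups sit only in 4 and leave again as methanol when 5 forms)
Why: Thallium(III) nitrate oxidative rearrangement of a 2'-hydroxychalcone, in which oxythallation of the enone triggers 1,2-migration of the very electron-rich 2,4,5-trimethoxyphenyl group from Cβ to Cα with loss of Tl(I), and acid then closes the 2'-OH onto the acetal carbon with loss of two MeOH, removing the racemic centre of 4.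

Step 3
Reactants: 5 5,7,8-trimethoxy-3-(2,4,5-trimethoxyphenyl)-4H-chromen-4-one
Product: 6 5-hydroxy-7,8-dimethoxy-3-(2,4,5-trimethoxyphenyl)-4H-chromen-4-one
Conditions: BCl3 (1.5 equiv, 1 M in CH2Cl2), CH2Cl2, −78 → 0 °C, 1 h; H2O quench
Reagents that add atoms: none
Why: Chelation-controlled Lewis-acid ether cleavage, where BCl3 bound to the C4 carbonyl cleaves only the peri 5-OMe through a six-membered borate chelate and the limited stoichiometry and low temperature spare the other five methyl ethers.

Step 4
Reactants: 6 5-hydroxy-7,8-dimethoxy-3-(2,4,5-trimethoxyphenyl)-4H-chromen-4-one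
Product: 8 7-methoxy-3-(2,4,5-trimethoxyphenyl)-4H-chromene-4,5,8-trione, via C8 hemiketal 7 (not isolated)
Conditions: PhI(OAc)2 (1.1 equiv), MeCN/H2O 4:1, 0 °C → rt, 30 min
Reagents that add atoms: water, O
Why: Hypervalent-iodine oxidative demethylation of a p-methoxyphenol to the p-quinone, in which ligand exchange at the 5-OH directs water to C8 para to it and the hemiketal loses MeOH, while PhI(OAc)2 without an acid activator leaves the phenol-free trimethoxyphenyl ring alone.

Step 5
Reactants: 8 7-methoxy-3-(2,4,5-trimethoxyphenyl)-4H-chromene-4,5,8-trione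
Product: 10 5,8-dihydroxy-7-methoxy-6-(3-methylbut-2-en-1-yl)-3-(2,4,5-trimethoxyphenyl)-4H-chromen-4-one, via C8 quinol adduct 9 (not isolated)
Conditions: tributyl(3-methylbut-2-en-1-yl)stannane (1.5 equiv), BF3·OEt2 (2.5 equiv), CH2Cl2, −78 → −40 °C, 1 h, Ar; degassed aq KF work-up
Reagents that add atoms: tributyl(3-methylbut-2-en-1-yl)stannane, CCCC[Sn](CCCC)(CCCC)CC=C(C)C
Why: Naruta-type BF3-mediated allylstannane–quinone coupling, a known reaction type not yet shown on a chromone-5,8-quinone, in which γ-attack on the more electrophilic C8 carbonyl (C5=O is a doubly vinylogous ester) gives quinol 9, a [3,3] shift across C7=C6 delivers the CH2 terminus to C6 (the only unsubstituted quinone carbon), and enolisation gives the linear-prenyl hydroquinone with no stereocentre left.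

**Compound list**
1 | 1-(2-hydroxy-3,4,6-trimethoxyphenyl)ethan-1-one | CC(=O)c1c(O)c(OC)c(OC)cc1OC | starting material
2 | 2,4,5-trimethoxybenzaldehyde | COc1cc(OC)c(C=O)cc1OC | starting material
3 | (E)-1-(2-hydroxy-3,4,6-trimethoxyphenyl)-3-(2,4,5-trimethoxyphenyl)prop-2-en-1-one | COc1cc(OC)c(/C=C/C(=O)c2c(O)c(OC)c(OC)cc2OC)cc1OC | intermediate
4 | 1-(2-hydroxy-3,4,6-trimethoxyphenyl)-3,3-dimethoxy-2-(2,4,5-trimethoxyphenyl)propan-1-one (racemic, not isolated) | COc1cc(OC)c(C(C(OC)OC)C(=O)c2c(O)c(OC)c(OC)cc2OC)cc1OC | intermediate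
5 | 5,7,8-trimethoxy-3-(2,4,5-trimethoxyphenyl)-4H-chromen-4-one | COc1cc(OC)c(-c2coc3c(OC)c(OC)cc(OC)c3c2=O)cc1OC | intermediate
6 | 5-hydroxy-7,8-dimethoxy-3-(2,4,5-trimethoxyphenyl)-4H-chromen-4-one | COc1cc(OC)c(-c2coc3c(OC)c(OC)cc(O)c3c2=O)cc1OC | intermediate
7 | 8-hydroxy-7,8-dimethoxy-3-(2,4,5-trimethoxyphenyl)-8H-chromene-4,5-dione (racemic hemiketal, not isolated) | COC1=CC(=O)C2=C(OC=C(c3cc(OC)c(OC)cc3OC)C2=O)C1(O)OC | intermediate
8 | 7-methoxy-3-(2,4,5-trimethoxyphenyl)-4H-chromene-4,5,8-trione | COC1=CC(=O)C2=C(OC=C(c3cc(OC)c(OC)cc3OC)C2=O)C1=O | intermediate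
9 | 8-hydroxy-7-methoxy-8-(2-methylbut-3-en-2-yl)-3-(2,4,5-trimethoxyphenyl)-8H-chromene-4,5-dione (racemic, present as its O-metalated form, not isolated) | COC1=CC(=O)C2=C(OC=C(c3cc(OC)c(OC)cc3OC)C2=O)C1(O)C(C)(C)C=C | intermediate
10 | 5,8-dihydroxy-7-methoxy-6-(3-methylbut-2-en-1-yl)-3-(2,4,5-trimethoxyphenyl)-4H-chromen-4-one | COc1cc(OC)c(-c2coc3c(O)c(OC)c(CC=C(C)C)c(O)c3c2=O)cc1OC | target

**Totals.** Total step count: 5. Longest linear sequence: 5 steps (1 or 2 → 10).

**Three steps most likely to fail**

Step 5 (quinone prenylation). The risks are the reverse-prenyl (1,1-dimethylallyl) isomer from direct SE2' conjugate addition, ipso attack at C7, and acid-induced chroman formation. The fallback sets out from 8 and comes back at 10. It transfers a symmetrical allyl group, for which 1,2-addition/[3,3] and direct 1,4-addition give the same product: allyltributylstannane and BF3·OEt2 in CH2Cl2 at −78 °C convert 8 into 6-allyl-5,8-dihydroxy-7-methoxy-3-(2,4,5-trimethoxyphenyl)-4H-chromen-4-one F4. Olefin cross-metathesis of this compound with 2-methylbut-2-ene (Grubbs II, 5 mol%, CH2Cl2/2-methylbut-2-ene, 40 °C) then builds the trisubstituted alkene and gives 10.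

Step 4 (oxidative demethylation). The risks are that the chelated 5-OH is sluggish toward iodine(III), that the electron-rich B ring is oxidised, or that water opens the activated pyranone at C2. The fallback sets out from 6 and comes back at 8. It replaces oxidative ether cleavage by Lewis-acid cleavage followed by a metal-oxide oxidation that cannot touch the B ring. Excess BCl3 (4 equiv, CH2Cl2, 0 °C → rt) acts on the 5-O-borate chelate of 6 and removes the twisted 8-OMe, which is flanked by O1 and the 7-OMe, giving 5,8-dihydroxy-7-methoxy-3-(2,4,5-trimethoxyphenyl)-4H-chromen-4-one F3. Ag2O with MgSO4 in CH2Cl2 at rt oxidises this hydroquinone to 8. The selectivity for the 8-OMe over the 7-OMe and B-ring ethers is the uncertain point of this fallback.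

Step 2 (thallium rearrangement). The risks are oxidation or nitration of the two electron-rich rings and of the free 2'-phenol. The fallback sets out from 1 and comes back at 5, and replaces the aryl migration by a cross-coupling. Heating 1 with DMF-DMA (toluene, 90 °C) gives (E)-3-(dimethylamino)-1-(2-hydroxy-3,4,6-trimethoxyphenyl)prop-2-en-1-one F1. Iodine in MeOH at rt cyclises it to 3-iodo-5,7,8-trimethoxy-4H-chromen-4-one F2. Suzuki–Miyaura coupling with commercial (2,4,5-trimethoxyphenyl)boronic acid (Pd(dppf)Cl2, K2CO3, dioxane/H2O, 80 °C) gives 5; compounds 2 and 3 are then not needed.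

**Further compounds**
F1 | step 2 | (E)-3-(dimethylamino)-1-(2-hydroxy-3,4,6-trimethoxyphenyl)prop-2-en-1-one | CN(C)/C=C/C(=O)c1c(O)c(OC)c(OC)cc1OC
F2 | step 2 | 3-iodo-5,7,8-trimethoxy-4H-chromen-4-one | COc1cc(OC)c2c(c1OC)occ(I)c2=O
F3 | step 4 | 5,8-dihydroxy-7-methoxy-3-(2,4,5-trimethoxyphenyl)-4H-chromen-4-one | COc1cc(OC)c(-c2coc3c(O)c(OC)cc(O)c3c2=O)cc1OC
F4 | step 5 | 6-allyl-5,8-dihydroxy-7-methoxy-3-(2,4,5-trimethoxyphenyl)-4H-chromen-4-one | COc1cc(OC)c(-c2coc3c(O)c(OC)c(CC=C)c(O)c3c2=O)cc1OC
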